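**Retrosynthetic overview**
- The only ring of the target, the oxolane, is closed last, in the way lignan biosynthesis is presumed to close it: the C9′ hydroxyl adds (5-exo) to a C7 para-quinone methide.
- The quinone methide is made by direct dehydrogenation of the unprotected seco-lignan triol, with no differentiation of the two phenols (the microscopic reverse of the reductase step that links oxolane and seco lignans).
- The triol comes from a dioxolanone acid that already carries C8, C8′ and both aryl groups, by LiAlH4 reduction and debenzylation.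
- Both benzyl groups come from one bromide: an acetal-controlled quaternisation at C8′ and an anti-selective alkylation at C8 of a malate dianion.
- Backbone C9′–C8′–C8–C9 and the C8′ configuration come from diisopropyl (S)-malate; ring order: temporary dioxolanone auxiliary (made in step 4, destroyed in step 6), then the oxolane (step 8).

Assumption: the SMILES is read as olivil, 7S,8R,8′S (oxolane 2S,3R,4S); lignan numbering is used, C7/C8/C9 for the half whose aryl carbon enters the ring and C7′/C8′/C9′ for the benzyl/tertiary-carbinol half. 4-(Benzyloxy)-3-methoxybenzyl alcohol, diisopropyl (S)-malate, pivalaldehyde, vanillin and O-benzylvanillin are taken as purchasable.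

**Route**

Step 1
Reactants: 1 4-(benzyloxy)-3-methoxybenzyl alcohol
Product: 2 4-(benzyloxy)-3-methoxybenzyl bromide
Conditions: PBr3 (0.4 equiv), CH2Cl2, 0 °C, 1 h; used crude
Reagents that add atoms: phosphorus tribromide, BrP(Br)Br
Why: SN2 bromination of an electron-rich benzylic alcohol through its phosphite ester; no stereocentre is involved.

Step 2
Reactants: 3 diisopropyl (S)-malate; 2 4-(benzyloxy)-3-methoxybenzyl bromide
Product: 5 diisopropyl (2S,3R)-3-[4-(benzyloxy)-3-methoxybenzyl]-2-hydroxybutanedioate, via dilithium alkoxide-enolate 4 (not isolated)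
Conditions: LiN(SiMe3)2 (2.1 equiv), THF, −78 to −20 °C; then 2 (1.0 equiv), −78 to −10 °C; 1 M HCl quench
Reagents that add atoms: none
Why: Fráter–Seebach alkylation: the chelated alkoxide-enolate is benzylated anti to the C2 oxygen, which sets C8 (3R, about 9:1 dr expected, minor syn isomer removed by chromatography) and leaves C2 (the future C8′) untouched.

Step 3
Reactants: 5 diisopropyl (2S,3R)-3-[4-(benzyloxy)-3-methoxybenzyl]-2-hydroxybutanedioate
Product: 6 (2S,3R)-3-[4-(benzyloxy)-3-methoxybenzyl]-2-hydroxybutanedioic acid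
Conditions: KOH (4 equiv), EtOH/H2O, 0 °C to rt, 16 h; then 2 M HCl to pH 1
Reagents that add atoms: potassium hydroxide, [K+].[OH-]
Why: Ester saponification under mild conditions; once the first carboxylate has formed the α-proton at C3 is no longer acidic, so C8 does not epimerise.

Step 4
Reactants: 6 (2S,3R)-3-[4-(benzyloxy)-3-methoxybenzyl]-2-hydroxybutanedioic acid
Product: 7 (2R)-3-[4-(benzyloxy)-3-methoxyphenyl]-2-[(2S,4S)-2-tert-butyl-5-oxo-1,3-dioxolan-4-yl]propanoic acid
Conditions: t-BuCHO (3 equiv), TsOH·H2O (5 mol%), H2SO4 (1 mol%), pentane/CH2Cl2, reflux, Dean–Stark; recrystallise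
Reagents that add atoms: pivalaldehyde (2,2-dimethylpropanal), CC(C)(C)C=O
Why: Acid-catalysed acetalisation of the α-hydroxy acid unit (Seebach dioxolanone formation), five-membered dioxolanone preferred over the six-membered dioxanone; the new acetal centre (2S) is set cis to the side chain under thermodynamic control.

Step 5
Reactants: 7 (2R)-3-[4-(benzyloxy)-3-methoxyphenyl]-2-[(2S,4S)-2-tert-butyl-5-oxo-1,3-dioxolan-4-yl]propanoic acid; 2 4-(benzyloxy)-3-methoxybenzyl bromide
Product: 9 (2R)-3-[4-(benzyloxy)-3-methoxyphenyl]-2-{(2S,4S)-4-[4-(benzyloxy)-3-methoxybenzyl]-2-tert-butyl-5-oxo-1,3-dioxolan-4-yl}propanoic acid, via dilithium carboxylate-enolate 8 (not isolated)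
Conditions: LiN(SiMe3)2 (2.2 equiv), THF, −78 °C, 45 min; then 2 (1.2 equiv), −78 to −30 °C; 1 M HCl quench
Reagents that add atoms: none
Why: Seebach self-regeneration of stereocentres: only the dioxolanone α-proton is removed (the carboxylate α-proton is far less acidic), and the bromide attacks the enolate anti to the tert-butyl group, the face the hydrogen had occupied, which gives the quaternary C8′ with net retention.

Step 6
Reactants: 9 (2R)-3-[4-(benzyloxy)-3-methoxyphenyl]-2-{(2S,4S)-4-[4-(benzyloxy)-3-methoxybenzyl]-2-tert-butyl-5-oxo-1,3-dioxolan-4-yl}propanoic acid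
Product: 10 (2S,3S)-2,3-bis[4-(benzyloxy)-3-methoxybenzyl]butane-1,2,4-triol
Conditions: LiAlH4 (5 equiv), THF, 0 °C to reflux, 3 h; aqueous work-up
Reagents that add atoms: none
Why: LiAlH4 reduction of the carboxylic acid and of the dioxolanone acyl group (the hemiacetal collapses and the released pivalaldehyde is reduced); no stereocentre is touched, and the C8 descriptor changes from R to S only because substituent ranks change.

Step 7
Reactants: 10 (2S,3S)-2,3-bis[4-(benzyloxy)-3-methoxybenzyl]butane-1,2,4-triol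
Product: 11 (2S,3S)-2,3-bis(4-hydroxy-3-methoxybenzyl)butane-1,2,4-triol
Conditions: H2 (1 atm), 10% Pd/C, EtOAc/MeOH, rt
Reagents that add atoms: none
Why: Hydrogenolysis of the two aryl benzyl ethers; the molecule has no other benzylic C–O bond.

Step 8
Reactants: 11 (2S,3S)-2,3-bis(4-hydroxy-3-methoxybenzyl)butane-1,2,4-triol
Product: 13 (3S,4R,5S)-5-(4-hydroxy-3-methoxyphenyl)-3-(4-hydroxy-3-methoxybenzyl)-4-(hydroxymethyl)oxolan-3-ol (olivil; the target), via C7 para-quinone methide 12 (not isolated)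
Conditions: DDQ (1.0 equiv, added over 30 min), 1,4-dioxane/CH2Cl2 (1:1), 0 °C; filter off the hydroquinone, chromatography
Reagents that add atoms: none
Why: Proposed new method: DDQ removes hydride from a benzylic CH2 of a free guaiacyl phenol to give a para-quinone methide (closest known reaction: DDQ dehydrogenation of 4-alkyl-2-methoxyphenols with capture of the quinone methide by an alcohol); C7 should react before C7′ because the cation-like transition state at C7′ is destabilised by the β-hydroxyl on C8′ and hindered by the quaternary centre; quinone methide 12 has a single 5-exo trap, the primary C9′ hydroxyl (the C9 and C8′ hydroxyls could only give oxetanes), which adds anti to the C8 hydroxymethyl group through an envelope with aryl and CH2OH pseudo-equatorial, setting C7 as S (aryl trans to CH2OH).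

**Compound list**

1 | 4-(benzyloxy)-3-methoxybenzyl alcohol | COc1cc(CO)ccc1OCc1ccccc1 | starting material
2 | 4-(benzyloxy)-3-methoxybenzyl bromide | COc1cc(CBr)ccc1OCc1ccccc1 | intermediate
3 | diisopropyl (S)-malate | CC(C)OC(=O)C[C@H](O)C(=O)OC(C)C | starting material
4 | dilithium alkoxide-enolate of 3 (formed in the flask) | CC(C)OC(=O)[C@@H]([O-])C=C([O-])OC(C)C.[Li+].[Li+] | intermediate
5 | diisopropyl (2S,3R)-3-[4-(benzyloxy)-3-methoxybenzyl]-2-hydroxybutanedioate | CC(C)OC(=O)[C@H](Cc1ccc(OCc2ccccc2)c(OC)c1)[C@H](O)C(=O)OC(C)C | intermediate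
6 | (2S,3R)-3-[4-(benzyloxy)-3-methoxybenzyl]-2-hydroxybutanedioic acid | OC(=O)[C@H](Cc1ccc(OCc2ccccc2)c(OC)c1)[C@H](O)C(=O)O | intermediate
7 | (2R)-3-[4-(benzyloxy)-3-methoxyphenyl]-2-[(2S,4S)-2-tert-butyl-5-oxo-1,3-dioxolan-4-yl]propanoic acid (tert-butyl cis to the side chain) | OC(=O)[C@H](Cc1ccc(OCc2ccccc2)c(OC)c1)[C@@H]1O[C@H](C(C)(C)C)OC1=O | intermediate
8 | dilithium carboxylate-enolate of 7 (formed in the flask) | [O-]C(=O)[C@H](Cc1ccc(OCc2ccccc2)c(OC)c1)C1=C([O-])O[C@@H](C(C)(C)C)O1.[Li+].[Li+] | intermediate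
9 | (2R)-3-[4-(benzyloxy)-3-methoxyphenyl]-2-{(2S,4S)-4-[4-(benzyloxy)-3-methoxybenzyl]-2-tert-butyl-5-oxo-1,3-dioxolan-4-yl}propanoic acid (new benzyl trans to tert-butyl) | OC(=O)[C@H](Cc1ccc(OCc2ccccc2)c(OC)c1)[C@]1(Cc2ccc(OCc3ccccc3)c(OC)c2)O[C@H](C(C)(C)C)OC1=O | intermediate
10 | (2S,3S)-2,3-bis[4-(benzyloxy)-3-methoxybenzyl]butane-1,2,4-triol | COc1cc(C[C@@](O)(CO)[C@H](CO)Cc2ccc(OCc3ccccc3)c(OC)c2)ccc1OCc1ccccc1 | intermediate
11 | (2S,3S)-2,3-bis(4-hydroxy-3-methoxybenzyl)butane-1,2,4-triol (seco-lignan triol) | COc1cc(C[C@@](O)(CO)[C@H](CO)Cc2ccc(O)c(OC)c2)ccc1O | intermediate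
12 | 4-[(2S,3S)-3,4-dihydroxy-3-(4-hydroxy-3-methoxybenzyl)-2-(hydroxymethyl)butylidene]-2-methoxycyclohexa-2,5-dien-1-one (C7 para-quinone methide, formed in the flask) | COC1=CC(=C[C@@H](CO)[C@](O)(CO)Cc2ccc(O)c(OC)c2)C=CC1=O | intermediate
13 | (3S,4R,5S)-5-(4-hydroxy-3-methoxyphenyl)-3-(4-hydroxy-3-methoxybenzyl)-4-(hydroxymethyl)oxolan-3-ol (olivil, 7S,8R,8′S) | COc1cc(C[C@@]2(O)CO[C@H](c3ccc(O)c(OC)c3)[C@H]2CO)ccc1O | target

**Step count**

Total: 8 steps. Longest linear sequence: 8 steps from 1 (7 from malate 3).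

**Steps most likely to fail, with fallbacks**

Step 8 is the most likely to fail. The risks are oxidation at C7′ instead of C7 (giving the regioisomeric oxolane through the C9 hydroxyl), further oxidation of the product at its new benzylic ether C–H, and acid-promoted closure to the aryltetralin. The fallback enforces the site of oxidation by orthogonal phenol protection; it sets out from 7 and comes back at 13. Vanillin is silylated (iPr3SiCl, imidazole, DMF) to 3-methoxy-4-(triisopropylsilyloxy)benzaldehyde F1, reduced (NaBH4, MeOH) to [3-methoxy-4-(triisopropylsilyloxy)phenyl]methanol F2 and brominated (PBr3, cat. pyridine, Et2O, 0 °C) to 3-methoxy-4-(triisopropylsilyloxy)benzyl bromide F3. F3 takes the place of 2 in the enolate alkylation of 7 (conditions of step 5) and gives the mixed-ether dioxolanone acid F4. LiAlH4 reduces it to the mixed-ether triol F5, and hydrogenolysis (H2, Pd/C) frees only the phenol of the C7 ring to give the mono-phenol triol F6. DDQ (1.0 equiv, dioxane/CH2Cl2, 0 °C) can then form a quinone methide only at C7 and closes it to olivil 4′-O-triisopropylsilyl ether F7. Bu4NF buffered with AcOH (THF, 0 °C) gives 13.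

Step 5 is second. The risks are low reactivity or fragmentation of the carboxylate-enolate 8 and incomplete facial control at the hindered quaternary centre. The fallback replaces acetal control by 1,2-induction in a lactone; it sets out from 7 and comes back at 10. BH3·SMe2 (THF, 0 °C to rt) reduces only the carboxylic acid, and the new primary alcohol opens the dioxolanone (cat. TsOH, CH2Cl2) to the cis-hydroxy lactone (3S,4S)-4-[4-(benzyloxy)-3-methoxybenzyl]-3-hydroxyoxolan-2-one F8. Its alkoxide-enolate (LiN(iPr)2, 2.2 equiv, THF, −78 °C) is benzylated with 2 anti to the C4 benzyl group to give (3S,4S)-3,4-bis[4-(benzyloxy)-3-methoxybenzyl]-3-hydroxyoxolan-2-one F9, which has the same C8′ configuration as 9. LiAlH4 reduces F9 to triol 10.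

Step 2 is third. The risks are sluggish alkylation of dianion 4 and an anti:syn ratio below about 9:1. The fallback makes the C7–C8 bond by carbonyl addition and then removes the benzylic oxygen; it sets out from 3 and comes back at 6. Dianion 4 (from 3, LiN(SiMe3)2) adds to 4-(benzyloxy)-3-methoxybenzaldehyde at −78 °C, and the aldolate lactonises on acidic work-up to propan-2-yl (3S,4S)-2-[4-(benzyloxy)-3-methoxyphenyl]-4-hydroxy-5-oxooxolane-3-carboxylate F10; both C2 epimers are carried on, since that centre is removed next. Ionic hydrogenation (Et3SiH, CF3CO2H, CH2Cl2, 0 °C) cleaves the benzylic lactone C–O bond to (2S,3R)-3-[4-(benzyloxy)-3-methoxybenzyl]-2-hydroxy-4-oxo-4-(propan-2-yloxy)butanoic acid F11. Saponification (KOH, EtOH/H2O, then HCl) gives diacid 6.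

**Further compounds**

F1 | step 8 | 3-methoxy-4-(triisopropylsilyloxy)benzaldehyde | COc1cc(C=O)ccc1O[Si](C(C)C)(C(C)C)C(C)C
F2 | step 8 | [3-methoxy-4-(triisopropylsilyloxy)phenyl]methanol | COc1cc(CO)ccc1O[Si](C(C)C)(C(C)C)C(C)C
F3 | step 8 | 3-methoxy-4-(triisopropylsilyloxy)benzyl bromide | COc1cc(CBr)ccc1O[Si](C(C)C)(C(C)C)C(C)C
F4 | step 8 | (2R)-3-[4-(benzyloxy)-3-methoxyphenyl]-2-{(2S,4S)-2-tert-butyl-4-[3-methoxy-4-(triisopropylsilyloxy)benzyl]-5-oxo-1,3-dioxolan-4-yl}propanoic acid | OC(=O)[C@H](Cc1ccc(OCc2ccccc2)c(OC)c1)[C@]1(Cc2ccc(O[Si](C(C)C)(C(C)C)C(C)C)c(OC)c2)O[C@H](C(C)(C)C)OC1=O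
F5 | step 8 | (2S,3S)-3-[4-(benzyloxy)-3-methoxybenzyl]-2-[3-methoxy-4-(triisopropylsilyloxy)benzyl]butane-1,2,4-triol | COc1cc(C[C@@](O)(CO)[C@H](CO)Cc2ccc(OCc3ccccc3)c(OC)c2)ccc1O[Si](C(C)C)(C(C)C)C(C)C
F6 | step 8 | (2S,3S)-3-(4-hydroxy-3-methoxybenzyl)-2-[3-methoxy-4-(triisopropylsilyloxy)benzyl]butane-1,2,4-triol | COc1cc(C[C@@](O)(CO)[C@H](CO)Cc2ccc(O)c(OC)c2)ccc1O[Si](C(C)C)(C(C)C)C(C)C
F7 | step 8 | (3S,4R,5S)-5-(4-hydroxy-3-methoxyphenyl)-4-(hydroxymethyl)-3-[3-methoxy-4-(triisopropylsilyloxy)benzyl]oxolan-3-ol (olivil 4′-O-triisopropylsilyl ether) | COc1cc(C[C@@]2(O)CO[C@H](c3ccc(O)c(OC)c3)[C@H]2CO)ccc1O[Si](C(C)C)(C(C)C)C(C)C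
F8 | step 5 | (3S,4S)-4-[4-(benzyloxy)-3-methoxybenzyl]-3-hydroxyoxolan-2-one | O=C1OC[C@H](Cc2ccc(OCc3ccccc3)c(OC)c2)[C@@H]1O
F9 | step 5 | (3S,4S)-3,4-bis[4-(benzyloxy)-3-methoxybenzyl]-3-hydroxyoxolan-2-one | O=C1OC[C@H](Cc2ccc(OCc3ccccc3)c(OC)c2)[C@@]1(O)Cc1ccc(OCc2ccccc2)c(OC)c1
F10 | step 2 | propan-2-yl (3S,4S)-2-[4-(benzyloxy)-3-methoxyphenyl]-4-hydroxy-5-oxooxolane-3-carboxylate (both C2 epimers) | CC(C)OC(=O)[C@@H]1C(c2ccc(OCc3ccccc3)c(OC)c2)OC(=O)[C@H]1O
F11 | step 2 | (2S,3R)-3-[4-(benzyloxy)-3-methoxybenzyl]-2-hydroxy-4-oxo-4-(propan-2-yloxy)butanoic acid | CC(C)OC(=O)[C@H](Cc1ccc(OCc2ccccc2)c(OC)c1)[C@H](O)C(=O)O
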